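The pyranone ring of the flavanone is cut across C2–C3 and O1–C8a, the way a Danishefsky diene–aldehyde annulation would build it. The B-ring aldehyde, already carrying the threo side chain (Evans syn aldol), supplies C2 and the ring oxygen; ring A enters as a 2-fluoroaryl enol silane whose C4a=C8a–F unit mimics the diene's methoxyvinyl end. In one operation a catalytic asymmetric Mukaiyama aldol forges C2–C3 and sets C2, then fluoride unmasks the alkoxide, which closes O1–C8a by SNAr with loss of Me3SiF. The feature exploited is the electrophilic C8a of ring A, ortho to the C4 carbonyl and meta to both oxygens.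

Key step: step 10

Remarks and assumptions
- Numbering: flavanone atoms are O1, C2, C3, C4, C4a, C5–C8, C8a; the side chain is C7'' (carbinol), C8'' (aryloxy carbon), C9'' (CH2OH). The target is (2S,7''R,8''R), i.e. the threo side chain.
- Assumption: the (R)-tryptophan-derived boron catalyst of step 10 is taken to direct the enol silane to the Si face of the formyl group, which is what 2S requires. The sense should be confirmed on 3,4,5-trimethoxybenzaldehyde, and the enantiomeric catalyst used if it is opposite.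
- Metal salts and chelates that are only protonated or hydrolysed on work-up are not numbered.

Step 1
Reactants: 1 5-fluororesorcinol
Product: 2 1-(2-fluoro-4,6-dihydroxyphenyl)ethan-1-one
Conditions: AcOH, BF3·OEt2, 90 °C; aq. NaOAc work-up
Reagents that add atoms: acetic acid CC(=O)O
Why: Nencki-type Friedel–Crafts C-acylation should occur at the ring position ortho to one hydroxyl, para to the other and ortho to fluorine, as in the acylation of orcinol, the site between the two hydroxyls being more hindered.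

Step 2
Reactants: 2 1-(2-fluoro-4,6-dihydroxyphenyl)ethan-1-one
Product: 3 1-[2,4-bis(benzyloxy)-6-fluorophenyl]ethan-1-one
Conditions: BnBr (2.3 equiv), K2CO3, DMF, 60 °C
Reagents that add atoms: benzyl bromide BrCc1ccccc1
Why: Williamson etherification should benzylate both phenols (the chelated ortho one on warming) while the aryl fluoride, on a phenoxide-bearing ring, stays inert.

Step 3
Reactants: 3 1-[2,4-bis(benzyloxy)-6-fluorophenyl]ethan-1-one
Product: 4 {1-[2,4-bis(benzyloxy)-6-fluorophenyl]ethenyl}oxy(trimethyl)silane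
Conditions: TMSOTf, Et3N, CH2Cl2, 0 °C; used without chromatography
Reagents that add atoms: trimethylsilyl triflate C[Si](C)(C)OS(=O)(=O)C(F)(F)F
Why: Soft enolisation and O-silylation of a methyl ketone with a single enolisable site should give the enol silane cleanly.

Step 4
Reactants: 5 4-bromo-2,6-dimethoxyphenol
Product: 6 2-(4-bromo-2,6-dimethoxyphenoxy)acetic acid
Conditions: NaH (2.2 equiv), BrCH2CO2H, THF, 0 °C → reflux; then 1 M HCl
Reagents that add atoms: bromoacetic acid OC(=O)CBr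
Why: Williamson etherification, in which the phenoxide displaces bromide from sodium bromoacetate, whose carboxylate is protected as its salt.

Step 5
Reactants: 6 2-(4-bromo-2,6-dimethoxyphenoxy)acetic acid; 7 (4S)-4-benzyl-1,3-oxazolidin-2-one
Product: 9 (4S)-4-benzyl-3-[2-(4-bromo-2,6-dimethoxyphenoxy)acetyl]-1,3-oxazolidin-2-one, via mixed pivalic anhydride 8 (not isolated)
Conditions: PivCl, Et3N, THF, −20 °C; then 7, LiCl, rt
Reagents that add atoms: pivaloyl chloride CC(C)(C)C(Cl)=O (its acyl group is carried only by intermediate 8)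
Why: N-acylation of the oxazolidinone through the mixed anhydride should occur at the unhindered aryloxyacetyl carbonyl, with LiCl activating the auxiliary.

Step 6
Reactants: 9 (4S)-4-benzyl-3-[2-(4-bromo-2,6-dimethoxyphenoxy)acetyl]-1,3-oxazolidin-2-one; 10 4-(benzyloxy)benzaldehyde
Product: 12 (4S)-4-benzyl-3-[(2S,3R)-3-[4-(benzyloxy)phenyl]-2-(4-bromo-2,6-dimethoxyphenoxy)-3-hydroxypropanoyl]-1,3-oxazolidin-2-one, via Z-boron enolate 11 (not isolated)
Conditions: Bu2BOTf, iPr2NEt, CH2Cl2, −78 → 0 °C; then 10, −78 → 0 °C; pH 7 buffer, MeOH, H2O2, 0 °C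
Reagents that add atoms: dibutylboron triflate CCCCB(CCCC)OS(=O)(=O)C(F)(F)F (boron is carried only by intermediate 11)
Why: Evans syn aldol, in which the Z-boron enolate reacts through a Zimmerman–Traxler chair and the benzyl group of the auxiliary shields one enolate face, so the 2,3-syn (2S,3R) adduct should form and both side-chain stereocentres (the future C8'' and C7'') are set together.

Step 7
Reactants: 12 (4S)-4-benzyl-3-[(2S,3R)-3-[4-(benzyloxy)phenyl]-2-(4-bromo-2,6-dimethoxyphenoxy)-3-hydroxypropanoyl]-1,3-oxazolidin-2-one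
Product: 13 (1R,2R)-1-[4-(benzyloxy)phenyl]-2-(4-bromo-2,6-dimethoxyphenoxy)propane-1,3-diol
Conditions: LiBH4, THF, MeOH (1 equiv), 0 °C → rt
Reagents that add atoms: none
Why: Reductive cleavage of the imide by LiBH4 should give the 1,3-diol and release the auxiliary without touching either stereocentre (the descriptor at the aryloxy carbon changes from S to R only because CH2OH ranks below the carbinol carbon).

Step 8
Reactants: 13 (1R,2R)-1-[4-(benzyloxy)phenyl]-2-(4-bromo-2,6-dimethoxyphenoxy)propane-1,3-diol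
Product: 14 (4R,5R)-4-[4-(benzyloxy)phenyl]-5-(4-bromo-2,6-dimethoxyphenoxy)-2,2-dimethyl-1,3-dioxane
Conditions: 2,2-dimethoxypropane, PPTS (cat.), CH2Cl2, rt
Reagents that add atoms: 2,2-dimethoxypropane COC(C)(C)OC
Why: Acid-catalysed transketalisation should close the six-membered acetonide over the 1,3-diol, masking both hydroxyls for the organolithium, Lewis acid and fluoride steps.

Step 9
Reactants: 14 (4R,5R)-4-[4-(benzyloxy)phenyl]-5-(4-bromo-2,6-dimethoxyphenoxy)-2,2-dimethyl-1,3-dioxane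
Product: 16 4-{[(4R,5R)-4-[4-(benzyloxy)phenyl]-2,2-dimethyl-1,3-dioxan-5-yl]oxy}-3,5-dimethoxybenzaldehyde, via aryllithium 15 (not isolated)
Conditions: n-BuLi, THF, −78 °C; then DMF, −78 → 0 °C; aq. NH4Cl
Reagents that add atoms: N,N-dimethylformamide CN(C)C=O; n-butyllithium [Li]CCCC (lithium is carried only by intermediate 15)
Why: Bromine–lithium exchange at −78 °C should outpace any deprotonation, and Bouveault formylation of the aryllithium with DMF gives the aldehyde on work-up.

Step 10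
Reactants: 16 4-{[(4R,5R)-4-[4-(benzyloxy)phenyl]-2,2-dimethyl-1,3-dioxan-5-yl]oxy}-3,5-dimethoxybenzaldehyde; 4 {1-[2,4-bis(benzyloxy)-6-fluorophenyl]ethenyl}oxy(trimethyl)silane
Product: 18 (2S)-5,7-bis(benzyloxy)-2-(4-{[(4R,5R)-4-[4-(benzyloxy)phenyl]-2,2-dimethyl-1,3-dioxan-5-yl]oxy}-3,5-dimethoxyphenyl)-2,3-dihydro-4H-chromen-4-one, via TMS aldol ether 17 (not isolated)
Conditions: 4 (1.1 equiv), N-tosyl-(R)-tryptophan-derived B-n-butyl-1,3,2-oxazaborolidin-5-one (20 mol %), EtCN, −78 °C; then CsF (1.0 equiv), DMF, −20 → 0 °C; AcOH quench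
Reagents that add atoms: none
Why: The boron Lewis acid activates the formyl group of 16 and enol silane 4 adds through an open transition state (catalytic asymmetric Mukaiyama aldol), forging C2–C3 and passing the silyl group to oxygen to give β-silyloxy ketone 17; fluoride then cleaves the O–Si bond and the freed alkoxide attacks C8a, ortho to the C4 carbonyl, expelling fluoride through a Meisenheimer intermediate (intramolecular SNAr), so fluoride is regenerated and Me3SiF is the only by-product. The closest known reaction type is the Mukaiyama aldol–dihydropyranone annulation of Danishefsky-type dienes, with the C4a=C8a–F unit of ring A standing in for the methoxyvinyl terminus, joined to the SNAr closure of β-hydroxy 2-fluoroaryl ketones to chroman-4-ones. The pyranone ring closes in a 6-exo-trig addition–elimination at the arene carbon. C2 is the only new stereocentre and is set under catalyst control by Si-face attack on the aldehyde, the dioxane stereocentres being too remote to bias it; the SNAr step does not touch C2, so its configuration is carried into the ring unchanged. The step needs enantioface selectivity, and it needs ring closure to outrun retro-aldol cleavage and β-elimination of the alkoxide: the alkoxide is released only after C–C bond formation is complete, at low temperature and with a caesium counter-ion that does not chelate it to the carbonyl, and the ortho-acyl group leaves C8a as the only electrophilic arene carbon within reach.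

Step 11
Reactants: 18 (2S)-5,7-bis(benzyloxy)-2-(4-{[(4R,5R)-4-[4-(benzyloxy)phenyl]-2,2-dimethyl-1,3-dioxan-5-yl]oxy}-3,5-dimethoxyphenyl)-2,3-dihydro-4H-chromen-4-one
Product: 19 (2S)-5,7-bis(benzyloxy)-2-(4-{[(1R,2R)-1-[4-(benzyloxy)phenyl]-1,3-dihydroxypropan-2-yl]oxy}-3,5-dimethoxyphenyl)-2,3-dihydro-4H-chromen-4-one
Conditions: AcOH/H2O/THF (4:1:1), 40 °C
Reagents that add atoms: none
Why: Mild acid hydrolysis of the isopropylidene ketal should ionise at the ketal carbon and not at benzylic C7'', while the chromanone and the benzyl ethers are stable to dilute acetic acid.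

Step 12
Reactants: 19 (2S)-5,7-bis(benzyloxy)-2-(4-{[(1R,2R)-1-[4-(benzyloxy)phenyl]-1,3-dihydroxypropan-2-yl]oxy}-3,5-dimethoxyphenyl)-2,3-dihydro-4H-chromen-4-one
Product: 20 (2S)-5,7-dihydroxy-2-(4-{[(1R,2R)-1,3-dihydroxy-1-(4-hydroxyphenyl)propan-2-yl]oxy}-3,5-dimethoxyphenyl)-2,3-dihydro-4H-chromen-4-one (CNP0263993.1)
Conditions: H2 (1 atm), 10 % Pd/C, EtOAc, rt, stopped after uptake of 3 equiv
Reagents that add atoms: none
Why: Hydrogenolysis of the three aryl benzyl ethers should be faster than cleavage of the C2–O1 bond or the C7''–OH bond under neutral conditions, and no stereocentre is touched.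

Compound list
1 | 5-fluororesorcinol | Oc1cc(O)cc(F)c1 | starting material
2 | 1-(2-fluoro-4,6-dihydroxyphenyl)ethan-1-one | CC(=O)c1c(O)cc(O)cc1F | intermediate
3 | 1-[2,4-bis(benzyloxy)-6-fluorophenyl]ethan-1-one | CC(=O)c1c(OCc2ccccc2)cc(OCc2ccccc2)cc1F | intermediate
4 | {1-[2,4-bis(benzyloxy)-6-fluorophenyl]ethenyl}oxy(trimethyl)silane | C=C(O[Si](C)(C)C)c1c(OCc2ccccc2)cc(OCc2ccccc2)cc1F | intermediate
5 | 4-bromo-2,6-dimethoxyphenol | COc1cc(Br)cc(OC)c1O | starting material
6 | 2-(4-bromo-2,6-dimethoxyphenoxy)acetic acid | COc1cc(Br)cc(OC)c1OCC(=O)O | intermediate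
7 | (4S)-4-benzyl-1,3-oxazolidin-2-one | O=C1OC[C@H](Cc2ccccc2)N1 | starting material
8 | 2-(4-bromo-2,6-dimethoxyphenoxy)acetic pivalic anhydride | COc1cc(Br)cc(OC)c1OCC(=O)OC(=O)C(C)(C)C | intermediate
9 | (4S)-4-benzyl-3-[2-(4-bromo-2,6-dimethoxyphenoxy)acetyl]-1,3-oxazolidin-2-one | COc1cc(Br)cc(OC)c1OCC(=O)N1[C@@H](Cc2ccccc2)COC1=O | intermediate
10 | 4-(benzyloxy)benzaldehyde | O=Cc1ccc(OCc2ccccc2)cc1 | starting material
11 | (Z)-1-[(4S)-4-benzyl-2-oxo-1,3-oxazolidin-3-yl]-2-(4-bromo-2,6-dimethoxyphenoxy)ethenyl dibutylborinate | CCCCB(CCCC)O/C(=C\Oc1c(OC)cc(Br)cc1OC)N1[C@@H](Cc2ccccc2)COC1=O | intermediate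
12 | (4S)-4-benzyl-3-[(2S,3R)-3-[4-(benzyloxy)phenyl]-2-(4-bromo-2,6-dimethoxyphenoxy)-3-hydroxypropanoyl]-1,3-oxazolidin-2-one | O=C1OC[C@H](Cc2ccccc2)N1C(=O)[C@@H](Oc1c(OC)cc(Br)cc1OC)[C@H](O)c1ccc(OCc2ccccc2)cc1 | intermediate
13 | (1R,2R)-1-[4-(benzyloxy)phenyl]-2-(4-bromo-2,6-dimethoxyphenoxy)propane-1,3-diol | COc1cc(Br)cc(OC)c1O[C@H](CO)[C@H](O)c1ccc(OCc2ccccc2)cc1 | intermediate
14 | (4R,5R)-4-[4-(benzyloxy)phenyl]-5-(4-bromo-2,6-dimethoxyphenoxy)-2,2-dimethyl-1,3-dioxane | COc1cc(Br)cc(OC)c1O[C@@H]2COC(C)(C)O[C@@H]2c3ccc(OCc4ccccc4)cc3 | intermediate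
15 | (4-{[(4R,5R)-4-[4-(benzyloxy)phenyl]-2,2-dimethyl-1,3-dioxan-5-yl]oxy}-3,5-dimethoxyphenyl)lithium | COc1cc([Li])cc(OC)c1O[C@@H]2COC(C)(C)O[C@@H]2c3ccc(OCc4ccccc4)cc3 | intermediate
16 | 4-{[(4R,5R)-4-[4-(benzyloxy)phenyl]-2,2-dimethyl-1,3-dioxan-5-yl]oxy}-3,5-dimethoxybenzaldehyde | COc1cc(C=O)cc(OC)c1O[C@@H]2COC(C)(C)O[C@@H]2c3ccc(OCc4ccccc4)cc3 | intermediate
17 | (3S)-1-[2,4-bis(benzyloxy)-6-fluorophenyl]-3-(4-{[(4R,5R)-4-[4-(benzyloxy)phenyl]-2,2-dimethyl-1,3-dioxan-5-yl]oxy}-3,5-dimethoxyphenyl)-3-[(trimethylsilyl)oxy]propan-1-one | COc1cc([C@H](CC(=O)c2c(OCc3ccccc3)cc(OCc3ccccc3)cc2F)O[Si](C)(C)C)cc(OC)c1O[C@@H]4COC(C)(C)O[C@@H]4c5ccc(OCc6ccccc6)cc5 | intermediate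
18 | (2S)-5,7-bis(benzyloxy)-2-(4-{[(4R,5R)-4-[4-(benzyloxy)phenyl]-2,2-dimethyl-1,3-dioxan-5-yl]oxy}-3,5-dimethoxyphenyl)-2,3-dihydro-4H-chromen-4-one | COc1cc([C@@H]2CC(=O)c3c(OCc4ccccc4)cc(OCc4ccccc4)cc3O2)cc(OC)c1O[C@@H]5COC(C)(C)O[C@@H]5c6ccc(OCc7ccccc7)cc6 | intermediate
19 | (2S)-5,7-bis(benzyloxy)-2-(4-{[(1R,2R)-1-[4-(benzyloxy)phenyl]-1,3-dihydroxypropan-2-yl]oxy}-3,5-dimethoxyphenyl)-2,3-dihydro-4H-chromen-4-one | COc1cc([C@@H]2CC(=O)c3c(OCc4ccccc4)cc(OCc4ccccc4)cc3O2)cc(OC)c1O[C@H](CO)[C@H](O)c5ccc(OCc6ccccc6)cc5 | intermediate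
20 | (2S)-5,7-dihydroxy-2-(4-{[(1R,2R)-1,3-dihydroxy-1-(4-hydroxyphenyl)propan-2-yl]oxy}-3,5-dimethoxyphenyl)-2,3-dihydro-4H-chromen-4-one | COc1cc([C@@H]2CC(=O)c3c(O)cc(O)cc3O2)cc(OC)c1O[C@H](CO)[C@H](O)c1ccc(O)cc1 | target

Total step count: 12. Longest linear sequence: 9 steps (5 → 6 → 9 → 12 → 13 → 14 → 16 → 18 → 19 → 20, steps 4–12); the ring-A branch (steps 1–3) joins at step 10.

Steps most likely to fail

Step 10. The unmasked alkoxide may undergo retro-aldol cleavage or β-elimination to the enone before it closes onto C8a, which would erode the C2 configuration or divert material, and enantioface control in the aldol may be incomplete. The fallback sets out from 16 and returns at 18. Claisen–Schmidt condensation of 16 with commercial 1-[2,4-bis(benzyloxy)-6-hydroxyphenyl]ethan-1-one (KOH, EtOH/THF, rt) should give (E)-1-[2,4-bis(benzyloxy)-6-hydroxyphenyl]-3-(4-{[(4R,5R)-4-[4-(benzyloxy)phenyl]-2,2-dimethyl-1,3-dioxan-5-yl]oxy}-3,5-dimethoxyphenyl)prop-2-en-1-one F1. Intramolecular oxa-Michael cyclisation of the 2'-hydroxychalcone under a bifunctional quinidine- or quinine-derived thiourea catalyst (pseudoenantiomer selected for 2S) should then give 18, with preparative HPLC separation of the C2 epimers as a backstop.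

Step 12. Over-reduction may occur, with hydrogenolysis of the benzylic C7''–OH bond (most exposed once the para-phenol is free) or of the C2–O1 bond. The fallback sets out from 18 and returns at 20 by reversing the order of the two deprotections. Hydrogenolysis of 18 (H2, Pd/C, EtOAc), with the 7''-oxygen still locked in the dioxane, should give (2S)-5,7-dihydroxy-2-(4-{[(4R,5R)-4-(4-hydroxyphenyl)-2,2-dimethyl-1,3-dioxan-5-yl]oxy}-3,5-dimethoxyphenyl)-2,3-dihydro-4H-chromen-4-one F2, and brief treatment with aqueous acetic acid at rt should then release 20.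

Step 6. Enolisation of the hindered, electron-rich aryloxyacetyl imide may be sluggish, or the syn and facial selectivity may be eroded. The fallback sets out from 6 and returns at 13, setting both stereocentres by reduction instead of by an auxiliary. Fischer esterification of 6 (EtOH, cat. H2SO4) should give ethyl 2-(4-bromo-2,6-dimethoxyphenoxy)acetate F3. C-acylation of its lithium enolate (LiHMDS, THF, −78 °C) with 4-(benzyloxy)benzoyl chloride should give racemic ethyl 3-[4-(benzyloxy)phenyl]-2-(4-bromo-2,6-dimethoxyphenoxy)-3-oxopropanoate F4. Ru–TsDPEN transfer hydrogenation with dynamic kinetic resolution (HCO2H/Et3N, catalyst antipode chosen for the 3R carbinol), which is syn-selective for α-alkoxy β-keto esters, should give ethyl (2S,3R)-3-[4-(benzyloxy)phenyl]-2-(4-bromo-2,6-dimethoxyphenoxy)-3-hydroxypropanoate F5. LiBH4 reduction then gives 13.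

Further compounds
F1 | step 10 | (E)-1-[2,4-bis(benzyloxy)-6-hydroxyphenyl]-3-(4-{[(4R,5R)-4-[4-(benzyloxy)phenyl]-2,2-dimethyl-1,3-dioxan-5-yl]oxy}-3,5-dimethoxyphenyl)prop-2-en-1-one | COc1cc(/C=C/C(=O)c2c(O)cc(OCc3ccccc3)cc2OCc3ccccc3)cc(OC)c1O[C@@H]4COC(C)(C)O[C@@H]4c5ccc(OCc6ccccc6)cc5
F2 | step 12 | (2S)-5,7-dihydroxy-2-(4-{[(4R,5R)-4-(4-hydroxyphenyl)-2,2-dimethyl-1,3-dioxan-5-yl]oxy}-3,5-dimethoxyphenyl)-2,3-dihydro-4H-chromen-4-one | COc1cc([C@@H]2CC(=O)c3c(O)cc(O)cc3O2)cc(OC)c1O[C@@H]4COC(C)(C)O[C@@H]4c5ccc(O)cc5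
F3 | step 6 | ethyl 2-(4-bromo-2,6-dimethoxyphenoxy)acetate | CCOC(=O)COc1c(OC)cc(Br)cc1OC
F4 | step 6 | ethyl 3-[4-(benzyloxy)phenyl]-2-(4-bromo-2,6-dimethoxyphenoxy)-3-oxopropanoate (racemic) | CCOC(=O)C(Oc1c(OC)cc(Br)cc1OC)C(=O)c1ccc(OCc2ccccc2)cc1
F5 | step 6 | ethyl (2S,3R)-3-[4-(benzyloxy)phenyl]-2-(4-bromo-2,6-dimethoxyphenoxy)-3-hydroxypropanoate | CCOC(=O)[C@@H](Oc1c(OC)cc(Br)cc1OC)[C@H](O)c1ccc(OCc2ccccc2)cc1
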